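Watch side product A in the first hour of a run, and read one time off its curve. The share of target in target plus side product A, a selectivity, hangs on that time.

| flask | substrate | coupling partner | rival reagent | remark | time |
|---|---|---|---|---|---|
| alpha | 0.10 M | 0.070 M | 0.11 M | run made earlier |  |
| eta | 0.14 M | 0.070 M | 0.11 M | run made earlier |  |
| epsilon | 0.22 M | 0.070 M | 0.11 M | run made earlier |  |
| spring | 0.10 M (fed, over 1.0 h) | 0.0700 M | 0.110 M | all else is in the flask from the start; the feed brings no volume worth counting | 2.5 h |
| dawn | 0.10 M | 0.0700 M | 0.110 M | everything together at the start | 2.5 h |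
| dusk | 0.10 M | 0.0700 M | 0.110 M (fed, over 1.0 h) | all else is in the flask from the start; the feed brings no volume worth counting | 2.5 h |

| run | time / min | target / % | side product A / % |
|---|---|---|---|
| alpha | 8.00 | 35 | 3 |
| alpha | 15.0 | 44 | 9 |
| alpha | 25.0 | 52 | 6 |
| alpha | 50.0 | 59 | 11 |
| alpha | 90.0 | 58 | 10 |
| eta | 25.0 | 37 | 9 |
| eta | 50.0 | 41 | 9 |
| eta | 80.0 | 36 | 11 |
| eta | 90.0 | 39 | 9 |
| eta | 120 | 32 | 10 |
| epsilon | 10.0 | 24 | 3 |
| epsilon | 30.0 | 22 | 9 |
| epsilon | 60.0 | 17 | 11 |
| epsilon | 80.0 | 15 | 11 |
| epsilon | 120 | 10 | 9 |

(scatter of a reading: 1.5 percentage points)

- the best flask by share of target in target plus side product A; "all alike" if 1.5 percentage points covers them all (spring / dawn / dusk / all alike)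
- share of target in target plus side product A at the end, spring
- share of target in target plus side product A at the end, dawn
- share of target in target plus side product A at the end, dusk

- the numbers in the tables scatter with a standard deviation of 1.5 percentage points

In the alpha run, A starts steeply, with 3 % at 8.00 min, bends within the next readings and runs into a level. That level, in percent of the substrate charged, stays put while the charge goes from 0.10 M to 0.22 M:

| run | substrate charged | late level of A |
|---|---|---|
| alpha | 0.10 M | 10.5 % |
| eta | 0.14 M | 9.75 % |
| epsilon | 0.22 M | 10.3 % |

We freeze the mean, 10.2 %, as the risk a substrate molecule runs when it meets the full c(rival reagent). We read the flattening as rival reagent fading on its own clock. The first alpha reading, with its scatter, then gives 23.0 min: this is the rival window, the time constant with which A climbs to its level.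

Substrate arriving at time u meets a risk shrunk by exp(−u/τ), where τ is the window. Averaged over the feed in spring, that gives a factor 0.355, so A in spring is 3.61 %.

Dawn repeats the alpha recipe, so A there stays at 10.2 %. In dusk, rival reagent arrives late on average. From the alpha readings we take the charge not yet found in target or A: for dusk the value at 50.0 min, 30.0 %, and for dawn the value at 25.0 min, 42.0 %, so we reckon A in dusk at 7.28 %.

Holding target at 58 %, we reckon shares of 94.1 % for spring, 85.1 % for dawn and 88.8 % for dusk.

The forecast names spring, with 93 %, 83 % and 85 % for spring, dawn and dusk, adding “Rival was never varied, so dusk is uncertain”; ours stands 3.8 points above it at dusk.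

The flasks give spring as best, with 95.0 %, 85.6 % and 90.9 %.

    substrate + coupling partner → target (k = 1.30 L mol⁻¹ min⁻¹)
    substrate + rival reagent → side product A (k = 0.0922 L mol⁻¹ min⁻¹)
    rival reagent → decomposed reagent (k = 0.0476 min⁻¹)
    substrate + target → side product B (k = 0.0878 L mol⁻¹ min⁻¹)

The feed in spring spans 2.61 rival windows as we read them from one scattered reading, while the hidden constants put the dosing time at 3.4 lifetimes of rival reagent against everything charged. Our 3.61 % of A stands against 2.93 % in spring. The gap of 9.4 points between spring and dawn shrinks to 0.96 points when the loss of rival reagent to decomposed reagent is taken away. A neighbour of spring with 0.44 M of rival reagent keeps the factor 0.355, so the risk scaled by charge gives 14.5 % of A. That flask gives 10.6 %, and a share of 84.3 %.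

The runs are calculated for an exercise.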